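**Retrosynthetic overview**

- The strategy rests on C3 being a benzylic carbinol carbon bonded to C3a, the ring carbon ortho to the O1-bearing C7a. C3 is taken back to an aldehyde carbon tethered to the arene through O1–C2, and the C3–C3a bond is made by nickel/chromium-mediated addition of a C3a–I bond to that aldehyde.
- This closure forms the dihydrofuran ring (O1, C2, C3, C3a, C7a), the only ring built; the benzene ring is bought with acetyl, hydroxyl and halogen in place.
- C2 is set beforehand by palladium-catalysed asymmetric O-allylation of the 4-hydroxyl of the bromo-resacetophenone with racemic isopropenyloxirane; bromine is exchanged for iodine and the primary alcohol is oxidised just before the closure.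
- The C3 ester is disconnected to the trans carbinol and (Z)-4-acetoxy-2-methylbut-2-enoic acid, whose Z geometry is inherited from 3-methylfuran-2(5H)-one; the aryl silyl ether is removed last.

Key step: step 7

Assumption: the (S,S)-enantiomer of the DACH-phenyl bisphosphine ligand is expected, by analogy with the sense of induction of diene monoepoxides with acidic pronucleophiles, to give the (2R)-ether; the antipodal ligand is used if a trial run shows the opposite sense.

**Route**

Step 1
Reactants: 1 methacrolein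
Product: 2 rac-2-(prop-1-en-2-yl)oxirane
Conditions: Me3S+ I−, KOtBu, DMSO, 0 °C to rt; pentane extraction, careful distillation
Reagents that add atoms: trimethylsulfonium iodide, C[S+](C)C.[I-]
Why: Corey–Chaykovsky epoxidation, in which dimethylsulfonium methylide adds 1,2 to the enal carbonyl and the betaine closes to the vinyl epoxide; the racemate suffices because the next step converts both enantiomers.

Step 2
Reactants: 3 1-(5-bromo-2,4-dihydroxyphenyl)ethanone; 2 rac-2-(prop-1-en-2-yl)oxirane
Product: 4 1-[5-bromo-2-hydroxy-4-{[(2R)-1-hydroxy-3-methylbut-3-en-2-yl]oxy}phenyl]ethanone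
Conditions: Pd2(dba)3·CHCl3 (1 mol%), (S,S)-DACH-phenyl bisphosphine ligand [N,N'-(1S,2S)-cyclohexane-1,2-diylbis(2-diphenylphosphinobenzamide)] (3 mol%), CH2Cl2, rt
Reagents that add atoms: none
Why: Tsuji–Trost allylic etherification run as a dynamic kinetic asymmetric transformation, in which zerovalent palladium opens either epoxide enantiomer to π-allyl complexes that equilibrate through the unsubstituted CH2 terminus, the alkoxide takes the proton of the more acidic, non-chelated 4-hydroxyl and directs the phenoxide to the adjacent branched terminus, and the chiral ligand pocket sets C2 as R.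

Step 3
Reactants: 4 1-[5-bromo-2-hydroxy-4-{[(2R)-1-hydroxy-3-methylbut-3-en-2-yl]oxy}phenyl]ethanone
Product: 5 1-[5-bromo-2-(tert-butyldimethylsilyloxy)-4-{[(2R)-1-(tert-butyldimethylsilyloxy)-3-methylbut-3-en-2-yl]oxy}phenyl]ethanone
Conditions: TBSCl (3 equiv), imidazole, DMAP (cat.), DMF, rt
Reagents that add atoms: tert-butyldimethylsilyl chloride, CC(C)(C)[Si](C)(C)Cl
Why: Silyl ether formation on both the primary alcohol and the hydrogen-bonded phenol removes every free hydroxyl before the copper step and installs the phenol protecting group that is carried to the end.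

Step 4
Reactants: 5 1-[5-bromo-2-(tert-butyldimethylsilyloxy)-4-{[(2R)-1-(tert-butyldimethylsilyloxy)-3-methylbut-3-en-2-yl]oxy}phenyl]ethanone
Product: 6 1-[2-(tert-butyldimethylsilyloxy)-4-{[(2R)-1-(tert-butyldimethylsilyloxy)-3-methylbut-3-en-2-yl]oxy}-5-iodophenyl]ethanone
Conditions: CuI (10 mol%), trans-N,N'-dimethylcyclohexane-1,2-diamine (20 mol%), NaI (2 equiv), 1,4-dioxane, 110 °C, Ar
Reagents that add atoms: sodium iodide, [Na+].[I-]
Why: Copper-catalysed aromatic Finkelstein halogen exchange, pulled toward the aryl iodide by precipitation of NaBr from dioxane, supplies the iodide the nickel/chromium step needs, and with both hydroxyls silylated no copper-catalysed intramolecular O-arylation can compete.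

Step 5
Reactants: 6 1-[2-(tert-butyldimethylsilyloxy)-4-{[(2R)-1-(tert-butyldimethylsilyloxy)-3-methylbut-3-en-2-yl]oxy}-5-iodophenyl]ethanone
Product: 7 1-[2-(tert-butyldimethylsilyloxy)-4-{[(2R)-1-hydroxy-3-methylbut-3-en-2-yl]oxy}-5-iodophenyl]ethanone
Conditions: camphorsulfonic acid (10 mol%), MeOH/CH2Cl2 (1:1), 0 °C
Reagents that add atoms: none
Why: Selective desilylation by acid-catalysed methanolysis, which cleaves the unhindered primary alkyl silyl ether much faster than the aryl silyl ether, whose oxygen is a poor base, so only the primary alcohol is freed.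

Step 6
Reactants: 7 1-[2-(tert-butyldimethylsilyloxy)-4-{[(2R)-1-hydroxy-3-methylbut-3-en-2-yl]oxy}-5-iodophenyl]ethanone
Product: 8 (2R)-2-[4-acetyl-5-(tert-butyldimethylsilyloxy)-2-iodophenoxy]-3-methylbut-3-enal
Conditions: Dess–Martin periodinane (1.3 equiv), NaHCO3, CH2Cl2, 0 °C to rt; cold Na2S2O3/NaHCO3 wash, crude used at once
Reagents that add atoms: none
Why: Dess–Martin oxidation under bicarbonate buffer gives the aldehyde under neutral, non-enolising conditions, so the α-aryloxy β,γ-unsaturated aldehyde should keep its C2 configuration and its unconjugated double bond when used without chromatography.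

Step 7
Reactants: 8 (2R)-2-[4-acetyl-5-(tert-butyldimethylsilyloxy)-2-iodophenoxy]-3-methylbut-3-enal
Product: 9 1-[(2R,3S)-6-(tert-butyldimethylsilyloxy)-3-hydroxy-2-(prop-1-en-2-yl)-2,3-dihydro-1-benzofuran-5-yl]ethanone
Conditions: CrCl2 (5 equiv), NiCl2 (2 mol%), degassed DMF, 0.02 M, rt, Ar; aqueous work-up
Reagents that add atoms: none
Why: Zerovalent nickel, formed from NiCl2 by reduction with CrCl2, inserts into the C3a–I bond, the aryl group passes to trivalent chromium, and the arylchromium adds to the tethered aldehyde carbon to give the C3 carbinol after hydrolysis of the chromium alkoxide. The closest known reaction type is the nickel/chromium-mediated Nozaki–Hiyama–Kishi coupling of aryl and alkenyl iodides with aldehydes in its intramolecular form. The dihydrofuran ring (O1, C2, C3, C3a, C7a) closes in a 5-exo-trig mode through the new C3–C3a bond. The new C3 centre is controlled by the existing C2 centre, since the aldehyde should react through the rotamer that turns its metal-bound oxygen away from the isopropenyl group, placing hydroxyl and isopropenyl trans, (2R,3S). The step needs addition to the aldehyde alone, which the weakly basic, carbonyl-selective arylchromium secures, the acetyl ketone and the isopropenyl alkene (a possible 5-exo carbometalation acceptor) being inert at room temperature. The neutral medium should also keep the enolisable C2 centre from epimerising and the double bond from moving into conjugation.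

Step 8
Reactants: 10 3-methylfuran-2(5H)-one
Product: 13 4-methoxybenzyl (2Z)-4-acetoxy-2-methylbut-2-enoate, via sodium (2Z)-4-hydroxy-2-methylbut-2-enoate 11 (not isolated), via 4-methoxybenzyl (2Z)-4-hydroxy-2-methylbut-2-enoate 12 (not isolated)
Conditions: NaOH (1.0 equiv), H2O, 0 °C to rt, freeze-dry; 4-MeOC6H4CH2Cl, Bu4NI (cat.), DMF, rt; then Ac2O, pyridine, DMAP (cat.), 0 °C
Reagents that add atoms: sodium hydroxide, [Na+].[OH-]; 4-methoxybenzyl chloride, COc1ccc(CCl)cc1; acetic anhydride, CC(=O)OC(C)=O
Why: Saponification of the butenolide gives the hydroxy carboxylate with the cis geometry of the ring intact, SN2 alkylation of the carboxylate caps the acid, and acetylation of the primary alcohol in the same flask forestalls relactonisation.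

Step 9
Reactants: 13 4-methoxybenzyl (2Z)-4-acetoxy-2-methylbut-2-enoate
Product: 14 (2Z)-4-acetoxy-2-methylbut-2-enoic acid
Conditions: CF3CO2H, anisole, CH2Cl2, 0 °C
Reagents that add atoms: none
Why: Acidolysis of the 4-methoxybenzyl ester, with the benzyl cation trapped by anisole in a Friedel–Crafts alkylation, frees the acid without touching the acetate or the Z alkene.

Step 10
Reactants: 9 1-[(2R,3S)-6-(tert-butyldimethylsilyloxy)-3-hydroxy-2-(prop-1-en-2-yl)-2,3-dihydro-1-benzofuran-5-yl]ethanone; 14 (2Z)-4-acetoxy-2-methylbut-2-enoic acid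
Product: 16 (2R,3S)-5-acetyl-6-(tert-butyldimethylsilyloxy)-2-(prop-1-en-2-yl)-2,3-dihydro-1-benzofuran-3-yl (2Z)-4-acetoxy-2-methylbut-2-enoate, via 2,4,6-trichlorobenzoic mixed anhydride 15 (not isolated)
Conditions: 2,4,6-Cl3C6H2COCl, Et3N, toluene, rt; then 9, toluene, 60–70 °C, no DMAP
Reagents that add atoms: none
Why: Yamaguchi esterification, in which the alcohol attacks the unhindered enoyl carbonyl of the mixed anhydride, and leaving out DMAP avoids the reversible conjugate addition that turns angelate-type Z acyl donors into E isomers; C3 is not touched, so the trans relationship is kept.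

Step 11
Reactants: 16 (2R,3S)-5-acetyl-6-(tert-butyldimethylsilyloxy)-2-(prop-1-en-2-yl)-2,3-dihydro-1-benzofuran-3-yl (2Z)-4-acetoxy-2-methylbut-2-enoate
Product: 17 (2R,3S)-5-acetyl-6-hydroxy-2-(prop-1-en-2-yl)-2,3-dihydro-1-benzofuran-3-yl (2Z)-4-acetoxy-2-methylbut-2-enoate
Conditions: Bu4NF/AcOH (1:1, 1.2 equiv), THF, 0 °C
Reagents that add atoms: none
Why: Fluoride-induced desilylation of the aryl silyl ether, activated by the ortho acetyl group, is fast at 0 °C, and the acetic acid buffer protonates the phenoxide at once so that it can neither expel the para-benzylic C3 ester by a quinone methide pathway nor attack the acetate.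

**Compound list**

1 | methacrolein (2-methylprop-2-enal) | C=C(C)C=O | starting material
2 | rac-2-(prop-1-en-2-yl)oxirane | C=C(C)C1CO1 | intermediate
3 | 1-(5-bromo-2,4-dihydroxyphenyl)ethanone | CC(=O)c1cc(Br)c(O)cc1O | starting material
4 | 1-[5-bromo-2-hydroxy-4-{[(2R)-1-hydroxy-3-methylbut-3-en-2-yl]oxy}phenyl]ethanone | C=C(C)[C@H](CO)Oc1cc(O)c(C(C)=O)cc1Br | intermediate
5 | 1-[5-bromo-2-(tert-butyldimethylsilyloxy)-4-{[(2R)-1-(tert-butyldimethylsilyloxy)-3-methylbut-3-en-2-yl]oxy}phenyl]ethanone | C=C(C)[C@H](CO[Si](C)(C)C(C)(C)C)Oc1cc(O[Si](C)(C)C(C)(C)C)c(C(C)=O)cc1Br | intermediate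
6 | 1-[2-(tert-butyldimethylsilyloxy)-4-{[(2R)-1-(tert-butyldimethylsilyloxy)-3-methylbut-3-en-2-yl]oxy}-5-iodophenyl]ethanone | C=C(C)[C@H](CO[Si](C)(C)C(C)(C)C)Oc1cc(O[Si](C)(C)C(C)(C)C)c(C(C)=O)cc1I | intermediate
7 | 1-[2-(tert-butyldimethylsilyloxy)-4-{[(2R)-1-hydroxy-3-methylbut-3-en-2-yl]oxy}-5-iodophenyl]ethanone | C=C(C)[C@H](CO)Oc1cc(O[Si](C)(C)C(C)(C)C)c(C(C)=O)cc1I | intermediate
8 | (2R)-2-[4-acetyl-5-(tert-butyldimethylsilyloxy)-2-iodophenoxy]-3-methylbut-3-enal | C=C(C)[C@H](C=O)Oc1cc(O[Si](C)(C)C(C)(C)C)c(C(C)=O)cc1I | intermediate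
9 | 1-[(2R,3S)-6-(tert-butyldimethylsilyloxy)-3-hydroxy-2-(prop-1-en-2-yl)-2,3-dihydro-1-benzofuran-5-yl]ethanone (trans) | C=C(C)[C@H]1Oc2cc(O[Si](C)(C)C(C)(C)C)c(C(C)=O)cc2[C@@H]1O | intermediate
10 | 3-methylfuran-2(5H)-one | CC1=CCOC1=O | starting material
11 | sodium (2Z)-4-hydroxy-2-methylbut-2-enoate | [Na+].[O-]C(=O)/C(C)=C\CO | intermediate
12 | 4-methoxybenzyl (2Z)-4-hydroxy-2-methylbut-2-enoate | COc1ccc(COC(=O)/C(C)=C\CO)cc1 | intermediate
13 | 4-methoxybenzyl (2Z)-4-acetoxy-2-methylbut-2-enoate | COc1ccc(COC(=O)/C(C)=C\COC(C)=O)cc1 | intermediate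
14 | (2Z)-4-acetoxy-2-methylbut-2-enoic acid | OC(=O)/C(C)=C\COC(C)=O | intermediate
15 | (2Z)-4-acetoxy-2-methylbut-2-enoic 2,4,6-trichlorobenzoic anhydride | O=C(OC(=O)/C(C)=C\COC(C)=O)c1c(Cl)cc(Cl)cc1Cl | intermediate
16 | (2R,3S)-5-acetyl-6-(tert-butyldimethylsilyloxy)-2-(prop-1-en-2-yl)-2,3-dihydro-1-benzofuran-3-yl (2Z)-4-acetoxy-2-methylbut-2-enoate | C=C(C)[C@H]1Oc2cc(O[Si](C)(C)C(C)(C)C)c(C(C)=O)cc2[C@@H]1OC(=O)/C(C)=C\COC(C)=O | intermediate
17 | (2R,3S)-5-acetyl-6-hydroxy-2-(prop-1-en-2-yl)-2,3-dihydro-1-benzofuran-3-yl (2Z)-4-acetoxy-2-methylbut-2-enoate | C=C(C)[C@H]1Oc2cc(O)c(C(C)=O)cc2[C@@H]1OC(=O)/C(C)=C\COC(C)=O | target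

**Step count**

Total: 11 steps. Longest linear sequence: 9 steps (steps 1–7, 10 and 11, from methacrolein); the acid branch (steps 8 and 9) joins at step 10.

**Steps most likely to fail**

Step 7. The addition to the aldehyde may show poor facial selectivity and favour the cis carbinol, and the aldehyde may enolise before the ring closes. The fallback sets out from 8 and accepts the closure even if it gives mainly the cis carbinol 1-[(2R,3R)-6-(tert-butyldimethylsilyloxy)-3-hydroxy-2-(prop-1-en-2-yl)-2,3-dihydro-1-benzofuran-5-yl]ethanone F1. F1 is esterified with acid 14 under Mitsunobu conditions (PPh3, diisopropyl azodicarboxylate, toluene, 0 °C). The unactivated carboxylate displaces the activated C3 oxygen from the face opposite the isopropenyl group with inversion, so C3 is set by substitution instead of by the carbonyl addition. The route is rejoined at 16.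

Step 2. The electron-poor aryl allyl ether may re-ionise under palladium, which would erode the branched-to-linear ratio and the enantiomeric purity, and the ligand may discriminate weakly with the 2-methyl-substituted allyl unit. The fallback sets out from 3 and forms the C2–O bond by Mitsunobu inversion instead.
- Isopropenylmagnesium bromide is added to commercial (tert-butyldimethylsilyloxy)acetaldehyde (THF, −78 °C) to give rac-1-(tert-butyldimethylsilyloxy)-3-methylbut-3-en-2-ol F2.
- Lipase-catalysed acylation (Candida antarctica lipase B, vinyl acetate) is expected, by the usual empirical rule for secondary alcohols, to leave (2S)-1-(tert-butyldimethylsilyloxy)-3-methylbut-3-en-2-ol F3 unreacted beside (2R)-1-(tert-butyldimethylsilyloxy)-3-methylbut-3-en-2-yl acetate F4.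
- F3 is coupled with the 4-hydroxyl of 3 (PPh3, diisopropyl azodicarboxylate, toluene, 0 °C) with inversion to give 1-[5-bromo-4-{[(2R)-1-(tert-butyldimethylsilyloxy)-3-methylbut-3-en-2-yl]oxy}-2-hydroxyphenyl]ethanone F5.
- Silylation of the phenol (TBSCl, imidazole, DMF) rejoins the route at 5.

Step 10. The activated acid may isomerise from Z to E by reversible conjugate addition of chloride or amine, and the hindered benzylic carbinol may acylate slowly. The fallback sets out from 9 and builds the Z alkene on the substrate.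
- Commercial ethyl 2-[bis(2,2,2-trifluoroethoxy)phosphoryl]propanoate is saponified under control (LiOH, 1 equiv, THF/H2O, 0 °C) to 2-[bis(2,2,2-trifluoroethoxy)phosphoryl]propanoic acid F6.
- F6 is coupled with 9 (dicyclohexylcarbodiimide, DMAP cat., CH2Cl2, 0 °C; no isomerisable alkene is present) to give (2R,3S)-5-acetyl-6-(tert-butyldimethylsilyloxy)-2-(prop-1-en-2-yl)-2,3-dihydro-1-benzofuran-3-yl 2-[bis(2,2,2-trifluoroethoxy)phosphoryl]propanoate F7, a mixture of epimers at the phosphorus-bearing carbon.
- Still–Gennari olefination of F7 (KN(SiMe3)2, 1.0 equiv, 18-crown-6, THF, −78 °C) with 2-oxoethyl acetate F8, freshly made by ozonolysis of (Z)-but-2-ene-1,4-diyl diacetate (O3, CH2Cl2, −78 °C; Me2S), should give the Z-enoate and rejoins the route at 16.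

**Further compounds**

F1 | step 7 | 1-[(2R,3R)-6-(tert-butyldimethylsilyloxy)-3-hydroxy-2-(prop-1-en-2-yl)-2,3-dihydro-1-benzofuran-5-yl]ethanone (cis) | C=C(C)[C@H]1Oc2cc(O[Si](C)(C)C(C)(C)C)c(C(C)=O)cc2[C@H]1O
F2 | step 2 | rac-1-(tert-butyldimethylsilyloxy)-3-methylbut-3-en-2-ol | C=C(C)C(O)CO[Si](C)(C)C(C)(C)C
F3 | step 2 | (2S)-1-(tert-butyldimethylsilyloxy)-3-methylbut-3-en-2-ol | C=C(C)[C@H](O)CO[Si](C)(C)C(C)(C)C
F4 | step 2 | (2R)-1-(tert-butyldimethylsilyloxy)-3-methylbut-3-en-2-yl acetate | C=C(C)[C@@H](OC(C)=O)CO[Si](C)(C)C(C)(C)C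
F5 | step 2 | 1-[5-bromo-4-{[(2R)-1-(tert-butyldimethylsilyloxy)-3-methylbut-3-en-2-yl]oxy}-2-hydroxyphenyl]ethanone | C=C(C)[C@H](CO[Si](C)(C)C(C)(C)C)Oc1cc(O)c(C(C)=O)cc1Br
F6 | step 10 | 2-[bis(2,2,2-trifluoroethoxy)phosphoryl]propanoic acid | CC(C(=O)O)P(=O)(OCC(F)(F)F)OCC(F)(F)F
F7 | step 10 | (2R,3S)-5-acetyl-6-(tert-butyldimethylsilyloxy)-2-(prop-1-en-2-yl)-2,3-dihydro-1-benzofuran-3-yl 2-[bis(2,2,2-trifluoroethoxy)phosphoryl]propanoate | C=C(C)[C@H]1Oc2cc(O[Si](C)(C)C(C)(C)C)c(C(C)=O)cc2[C@@H]1OC(=O)C(C)P(=O)(OCC(F)(F)F)OCC(F)(F)F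
F8 | step 10 | 2-oxoethyl acetate | CC(=O)OCC=O
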